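Count one chain for each Z charged, and the average chain in this flask becomes the share of the D charge standing as X, multiplied by the D charged per Z charged.

| setting | elm | alder | flask |
|---|---|---|---|
| D | 2.8 M | 2 M | 2.0 M |
| Z | 40 mM | 60 mM | 40 mM |
| remark | run made earlier | run made earlier |  |
| time |  |  | 10 d |

| run | time / d | X / % | D / % |
|---|---|---|---|
| elm | 0.625 | 30.7 | 69.7 |
| elm | 1.04 | 40.7 | 58.0 |
| elm | 1.67 | 50.0 | 49.4 |
| elm | 3.00 | 56.0 | 42.7 |
| elm | 5.00 | 58.3 | 40.7 |
| elm | 8.00 | 58.2 | 40.3 |
| alder | 1.67 | 51.1 | 47.7 |
| alder | 3.00 | 55.9 | 43.1 |
| alder | 5.00 | 56.0 | 40.8 |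
| alder | 6.00 | 57.0 | 40.2 |
| alder | 8.00 | 57.1 | 40.6 |

(readings scatter by 0.5 percentage points)

- average number of monomer units in a chain (chains begun, living or dead) at 10 d
- part of the D that has reacted at 10 d

- the average divides the monomer in chains by the number of chains begun, living and dead together
- the earlier runs do not show the number of chains; that part of a forecast is a guess

I carry the flask's charge ratio, 50.0, the D charged per Z charged. The last readings of the D left are 40.3% in elm and 40.6% in alder, though these runs differ in their charges of both D and Z, so I take the last elm reading of X, 58.2%, for the flask. Multiplying gives my average, 29.1, and the one chain per Z remains a guess, since the runs show no chain count.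

The forecast gives 29.5 units and 59.5% reacted, holding that “the plateau is a fixed fraction, not a fixed concentration”; its average stands above mine.

The flask gives 27.4 units and 56.8% reacted at 10 d, both within the forecast's margins, and at 100 d it stands at 27.4 and 56.9%.

    D + Z → L + X (k = 0.00773 /M/min)
    D + L → X + L, rate k2*[L]*[D] (k = 0.0159 /M/min)
    X + L → D + L, rate k3*[L] as long as [X] is above zero (k = 0.0120 /min)
    L + X → E (k = 3.41 × 10⁻⁴ /M/min)

In the flask at 10 d, Z stands at 0% of its charge, less than the 43% of D, and X stands at 54.8%, so the charge ratio gives 27.4 beside the 27.4 found. The neighbour charged with 0.16 M of Z has its ratio cut to 12.5, and with X at 54.3% the same product is 6.78, while that neighbour gives 6.78.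

The runs come from a simulation for an exercise.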